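**Retrosynthetic overview**

1. The target comes from its 5,7-di-O-MOM ether by acid cleavage of the two aryl acetals in the last step.
2. Ring C is the only ring made, by forming the O1–C2 bond. C2 is the benzylic carbon para to the ring B hydroxyl and next to the C3 carbinol, so Ag2O can take its C–H to a para-quinone methide. The ring A hydroxyl lying between the geranyl-bearing and the acyl-bearing carbons traps it, and the C3 stereocentre (chiral pool) directs C2 trans.
3. The open-chain (R)-ketol comes from the C4–C4a bond: lithiated 2-geranyl-1,3,5-tris(MOM)benzene adds to the Weinreb amide of O-protected (R)-4-hydroxyphenyllactic acid (D-tyrosine, diazotisation with retention). This is chosen over a Lewis-acid acylation of phloroglucinol, which would endanger the α-oxygenated stereocentre. The ring A oxygens are then told apart by full MOM cleavage and regioselective re-protection of the two unhindered phenols.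
4. The ring A piece comes from phloroglucinol tris-MOM ether by ortho-lithiation and alkylation with geranyl bromide. Rings A and B are bought intact.

Key step: step 11

Remark: geranyl = (2E)-3,7-dimethylocta-2,6-dien-1-yl, MOM = methoxymethyl, TBS = tert-butyldimethylsilyl, allyl = prop-2-en-1-yl; diazotisation of the α-amino acid is assumed to proceed with the usual net retention through carboxylate participation.

**Route**

Step 1
Reactants: 1 D-tyrosine
Product: 4 (R)-2-hydroxy-3-(4-hydroxyphenyl)propanoic acid, via diazonium carboxylate 2 (not isolated), via α-lactone 3 (not isolated)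
Conditions: NaNO2, 1 M aq. H2SO4, 0 °C → 23 °C
Reagents that add atoms: water, O
Why: Diazotisation–hydrolysis of an α-amino acid (van Slyke-type deamination) runs by double inversion, the carboxylate displacing N2 to give the α-lactone and water opening it, so the (R)-amine should give the (R)-alcohol with net retention.

Step 2
Reactants: 4 (R)-2-hydroxy-3-(4-hydroxyphenyl)propanoic acid
Product: 5 allyl (R)-3-[4-(allyloxy)phenyl]-2-hydroxypropanoate
Conditions: allyl bromide (2.5 equiv), K2CO3, DMF, 23 °C
Reagents that add atoms: allyl bromide, C=CCBr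
Why: Williamson-type O-alkylation in which carbonate ionises only the carboxylic acid and the phenol, so both are allylated in one operation while the secondary alcohol and the stereocentre are left alone.

Step 3
Reactants: 5 allyl (R)-3-[4-(allyloxy)phenyl]-2-hydroxypropanoate
Product: 6 allyl (R)-3-[4-(allyloxy)phenyl]-2-(tert-butyldimethylsilyloxy)propanoate
Conditions: TBSCl, imidazole, DMF, 23 °C
Reagents that add atoms: tert-butyldimethylsilyl chloride, CC(C)(C)[Si](C)(C)Cl
Why: Standard imidazole-promoted silylation of a secondary alcohol, which masks the only acidic proton before the organometallic steps.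

Step 4
Reactants: 6 allyl (R)-3-[4-(allyloxy)phenyl]-2-(tert-butyldimethylsilyloxy)propanoate
Product: 7 (R)-3-[4-(allyloxy)phenyl]-2-(tert-butyldimethylsilyloxy)-N-methoxy-N-methylpropanamide
Conditions: MeNH(OMe)·HCl, i-PrMgCl, THF, −20 → 0 °C
Reagents that add atoms: N,O-dimethylhydroxylamine hydrochloride, CNOC.Cl
Why: Weinreb amide formation by aminolysis of the ester with the chloromagnesium amide made in the flask, a nucleophilic but weakly basic reagent that should leave the α-silyloxy stereocentre intact at low temperature.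

Step 5
Reactants: 8 phloroglucinol
Product: 9 1,3,5-tris(methoxymethoxy)benzene
Conditions: NaH, MOMCl, DMF, 0 → 23 °C
Reagents that add atoms: chloromethyl methyl ether, COCCl
Why: Williamson etherification of the phenoxide with a hard chloromethyl ether gives O-alkylation and installs three ortho-directing groups.

Step 6
Reactants: 9 1,3,5-tris(methoxymethoxy)benzene; 10 geranyl bromide
Product: 12 2-geranyl-1,3,5-tris(methoxymethoxy)benzene, via aryllithium 11 (not isolated)
Conditions: n-BuLi, THF, 0 °C; then 10, −78 → 23 °C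
Reagents that add atoms: none
Why: Directed ortho-metalation between two OMOM groups followed by SN2 alkylation of the aryllithium with the primary allylic bromide, which should keep the E geometry of the geranyl chain.

Step 7
Reactants: 12 2-geranyl-1,3,5-tris(methoxymethoxy)benzene; 7 (R)-3-[4-(allyloxy)phenyl]-2-(tert-butyldimethylsilyloxy)-N-methoxy-N-methylpropanamide
Product: 15 (R)-3-[4-(allyloxy)phenyl]-2-(tert-butyldimethylsilyloxy)-1-[3-geranyl-2,4,6-tris(methoxymethoxy)phenyl]propan-1-one, via aryllithium 13 (not isolated), via tetrahedral lithium alkoxide 14 (not isolated)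
Conditions: n-BuLi (1.0 equiv per 12), THF, 0 °C; then 7 (0.8 equiv), −78 → 0 °C; sat. aq. NH4Cl
Reagents that add atoms: none
Why: Directed ortho-metalation at the position flanked by two OMOM groups (both such positions are equivalent) followed by Weinreb ketone synthesis, in which the chelated tetrahedral adduct 14 blocks a second addition and keeps the α-silyloxy stereocentre from enolising until the cold quench.

Step 8
Reactants: 15 (R)-3-[4-(allyloxy)phenyl]-2-(tert-butyldimethylsilyloxy)-1-[3-geranyl-2,4,6-tris(methoxymethoxy)phenyl]propan-1-one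
Product: 16 (R)-3-[4-(allyloxy)phenyl]-1-(3-geranyl-2,4,6-trihydroxyphenyl)-2-hydroxypropan-1-one
Conditions: 3 M aq. HCl–MeOH (1:5), 45 °C
Reagents that add atoms: none
Why: Acid-catalysed methanolysis of the three aryl MOM acetals and the secondary silyl ether, done because the two carbonyl-flanking oxygens can only be told apart at the free triol; the aryl allyl ether, the trisubstituted alkenes and the ketol stereocentre should tolerate dilute HCl in MeOH.

Step 9
Reactants: 16 (R)-3-[4-(allyloxy)phenyl]-1-(3-geranyl-2,4,6-trihydroxyphenyl)-2-hydroxypropan-1-one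
Product: 17 (R)-3-[4-(allyloxy)phenyl]-1-[3-geranyl-2-hydroxy-4,6-bis(methoxymethoxy)phenyl]-2-hydroxypropan-1-one
Conditions: MOMCl (2.1 equiv), K2CO3, acetone, 0 → 23 °C
Reagents that add atoms: chloromethyl methyl ether, COCCl
Why: Regioselective Williamson-type O-alkylation: the hydroxyl para to the carbonyl is the most acidic and the one flanked only by H and the acyl group is the more accessible chelating hydroxyl, whereas the hydroxyl wedged between geranyl and acyl stays hydrogen-bonded to the ketone, and carbonate does not ionise the aliphatic carbinol.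

Step 10
Reactants: 17 (R)-3-[4-(allyloxy)phenyl]-1-[3-geranyl-2-hydroxy-4,6-bis(methoxymethoxy)phenyl]-2-hydroxypropan-1-one
Product: 18 (R)-1-[3-geranyl-2-hydroxy-4,6-bis(methoxymethoxy)phenyl]-2-hydroxy-3-(4-hydroxyphenyl)propan-1-one
Conditions: Pd(PPh3)4 (5 mol %), morpholine, THF, 23 °C
Reagents that add atoms: none
Why: Tsuji–Trost-type deallylation, in which zerovalent palladium ionises the aryl allyl ether to a π-allyl complex that morpholine captures; the MOM ethers, the ketol and the C-bound geranyl group have no leaving group and should be inert.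

Step 11
Reactants: 18 (R)-1-[3-geranyl-2-hydroxy-4,6-bis(methoxymethoxy)phenyl]-2-hydroxy-3-(4-hydroxyphenyl)propan-1-one
Product: 20 (2R,3R)-8-geranyl-3-hydroxy-2-(4-hydroxyphenyl)-5,7-bis(methoxymethoxy)chroman-4-one, via para-quinone methide 19 (not isolated)
Conditions: Ag2O (2.5 equiv), 4 Å MS, CH2Cl2 (0.01 M), 23 °C, dark
Reagents that add atoms: none
Why: Ag2O (monovalent silver) removes two electrons and two protons from the 4-hydroxybenzyl unit of ring B (phenoxyl radical, then loss of the C2 hydrogen) to give para-quinone methide 19, and the ring A hydroxyl next to the geranyl group, once rotated out of its hydrogen bond to the C4 carbonyl, adds to the exocyclic carbon in an oxa-1,6-conjugate addition that restores the aromaticity of ring B. The closest known reaction type is the Ag2O oxidation of 4-alkylphenols to para-quinone methides with capture by an internal hydroxyl, as in oxidative flavan and benzodioxane ring closures. Ring C closes in the 6-exo-trig mode, O1 attacking C2 with the attacked C=C lying outside the new ring. The C2 stereocentre is set by the existing C3 carbinol: in the chair-like transition state the ring B aryl and the C3 hydroxyl both sit pseudo-equatorial, and because the addition is reversible through 19 the 2,3-trans (2R,3R) isomer should also be the thermodynamic sink. The step needs oxidation at ring B and not ring A (the acyl group and the chelated hydroxyl raise the oxidation potential of ring A), a single site of O-attack (the other carbonyl-flanking oxygen is a MOM ether), and ring closure faster than loss of the C3 hydrogen from 19 to the achiral α-hydroxychalcone (favoured by an intramolecular six-membered closure under base-free, dilute, aprotic conditions).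

Step 12
Reactants: 20 (2R,3R)-8-geranyl-3-hydroxy-2-(4-hydroxyphenyl)-5,7-bis(methoxymethoxy)chroman-4-one
Product: 21 (2R,3R)-8-geranyl-3,5,7-trihydroxy-2-(4-hydroxyphenyl)chroman-4-one
Conditions: 3 M aq. HCl–MeOH (1:5), 40 °C
Reagents that add atoms: none
Why: Acid-catalysed methanolysis of the two aryl MOM acetals under the mild conditions customary for prenylated flavonoids; a trans-dihydroflavonol does not epimerise in acid, so C2 and C3 should be kept.

**Compound list**

1 | D-tyrosine | N[C@H](Cc1ccc(O)cc1)C(=O)O | starting material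
2 | (R)-2-diazonio-3-(4-hydroxyphenyl)propanoate | N#[N+][C@H](Cc1ccc(O)cc1)C(=O)[O-] | intermediate
3 | (S)-3-(4-hydroxybenzyl)oxiran-2-one | O=C1O[C@H]1Cc2ccc(O)cc2 | intermediate
4 | (R)-2-hydroxy-3-(4-hydroxyphenyl)propanoic acid | OC(=O)[C@H](O)Cc1ccc(O)cc1 | intermediate
5 | allyl (R)-3-[4-(allyloxy)phenyl]-2-hydroxypropanoate | C=CCOC(=O)[C@H](O)Cc1ccc(OCC=C)cc1 | intermediate
6 | allyl (R)-3-[4-(allyloxy)phenyl]-2-(tert-butyldimethylsilyloxy)propanoate | C=CCOC(=O)[C@H](O[Si](C)(C)C(C)(C)C)Cc1ccc(OCC=C)cc1 | intermediate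
7 | (R)-3-[4-(allyloxy)phenyl]-2-(tert-butyldimethylsilyloxy)-N-methoxy-N-methylpropanamide | CON(C)C(=O)[C@H](O[Si](C)(C)C(C)(C)C)Cc1ccc(OCC=C)cc1 | intermediate
8 | phloroglucinol | Oc1cc(O)cc(O)c1 | starting material
9 | 1,3,5-tris(methoxymethoxy)benzene | COCOc1cc(OCOC)cc(OCOC)c1 | intermediate
10 | geranyl bromide | CC(C)=CCC/C(C)=C/CBr | starting material
11 | [2,4,6-tris(methoxymethoxy)phenyl]lithium | [Li]c1c(OCOC)cc(OCOC)cc1OCOC | intermediate
12 | 2-geranyl-1,3,5-tris(methoxymethoxy)benzene | CC(C)=CCC/C(C)=C/Cc1c(OCOC)cc(OCOC)cc1OCOC | intermediate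
13 | [3-geranyl-2,4,6-tris(methoxymethoxy)phenyl]lithium | CC(C)=CCC/C(C)=C/Cc1c(OCOC)cc(OCOC)c([Li])c1OCOC | intermediate
14 | lithium alkoxide of the N-methoxy-N-methyl hemiaminal formed from 13 and 7 (hemiaminal carbon not defined, C2 of the chain R) | CC(C)=CCC/C(C)=C/Cc1c(OCOC)cc(OCOC)c(C(O[Li])(N(C)OC)[C@H](O[Si](C)(C)C(C)(C)C)Cc2ccc(OCC=C)cc2)c1OCOC | intermediate
15 | (R)-3-[4-(allyloxy)phenyl]-2-(tert-butyldimethylsilyloxy)-1-[3-geranyl-2,4,6-tris(methoxymethoxy)phenyl]propan-1-one | CC(C)=CCC/C(C)=C/Cc1c(OCOC)cc(OCOC)c(C(=O)[C@H](O[Si](C)(C)C(C)(C)C)Cc2ccc(OCC=C)cc2)c1OCOC | intermediate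
16 | (R)-3-[4-(allyloxy)phenyl]-1-(3-geranyl-2,4,6-trihydroxyphenyl)-2-hydroxypropan-1-one | CC(C)=CCC/C(C)=C/Cc1c(O)cc(O)c(C(=O)[C@H](O)Cc2ccc(OCC=C)cc2)c1O | intermediate
17 | (R)-3-[4-(allyloxy)phenyl]-1-[3-geranyl-2-hydroxy-4,6-bis(methoxymethoxy)phenyl]-2-hydroxypropan-1-one | CC(C)=CCC/C(C)=C/Cc1c(OCOC)cc(OCOC)c(C(=O)[C@H](O)Cc2ccc(OCC=C)cc2)c1O | intermediate
18 | (R)-1-[3-geranyl-2-hydroxy-4,6-bis(methoxymethoxy)phenyl]-2-hydroxy-3-(4-hydroxyphenyl)propan-1-one | CC(C)=CCC/C(C)=C/Cc1c(OCOC)cc(OCOC)c(C(=O)[C@H](O)Cc2ccc(O)cc2)c1O | intermediate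
19 | (R)-4-{3-[3-geranyl-2-hydroxy-4,6-bis(methoxymethoxy)phenyl]-2-hydroxy-3-oxopropylidene}cyclohexa-2,5-dien-1-one | CC(C)=CCC/C(C)=C/Cc1c(OCOC)cc(OCOC)c(C(=O)[C@H](O)C=C2C=CC(=O)C=C2)c1O | intermediate
20 | (2R,3R)-8-geranyl-3-hydroxy-2-(4-hydroxyphenyl)-5,7-bis(methoxymethoxy)chroman-4-one | CC(C)=CCC/C(C)=C/Cc1c(OCOC)cc(OCOC)c2c1O[C@H](c1ccc(O)cc1)[C@@H](O)C2=O | intermediate
21 | (2R,3R)-8-geranyl-3,5,7-trihydroxy-2-(4-hydroxyphenyl)chroman-4-one (8-geranylaromadendrin, CNP0187235.1) | CC(C)=CCC/C(C)=C/Cc1c(O)cc(O)c2c1O[C@H](c1ccc(O)cc1)[C@@H](O)C2=O | target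

**Step count**

Total: 12 steps. Longest linear sequence: 10 steps (1 → 4 → 5 → 6 → 7 → 15 → 16 → 17 → 18 → 20 → 21; the ring A branch 8 → 9 → 12 joins at step 7).

**Steps most likely to fail**

Step 11. The one-electron oxidation of the unhindered ring B phenol may divert into intermolecular radical coupling before the second electron is removed. The quinone methide may also lose the C3 hydrogen faster than it is trapped, which would erase the C3 configuration. The fallback reaches the same O1–C2 bond without an oxidant, from an enantioenriched chalcone epoxide, using known reactions. It sets out from geranyl bromide 10 and comes back to the route at 20.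
- Commercial 2,4,6-trihydroxyacetophenone is C-geranylated with 10 (K2CO3, acetone) to 1-(3-geranyl-2,4,6-trihydroxyphenyl)ethanone F1.
- MOMCl/K2CO3 caps the two unhindered phenols to give 1-[3-geranyl-2-hydroxy-4,6-bis(methoxymethoxy)phenyl]ethanone F2.
- The remaining chelated phenol is allylated (allyl bromide, K2CO3, DMF, 60 °C) to 1-[2-(allyloxy)-3-geranyl-4,6-bis(methoxymethoxy)phenyl]ethanone F3.
- Claisen–Schmidt condensation with 4-(allyloxy)benzaldehyde (KOH, EtOH) gives (E)-1-[2-(allyloxy)-3-geranyl-4,6-bis(methoxymethoxy)phenyl]-3-[4-(allyloxy)phenyl]prop-2-en-1-one F4.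
- Juliá–Colonna epoxidation (poly-L-leucine, urea–H2O2, DBU, THF) should give [2-(allyloxy)-3-geranyl-4,6-bis(methoxymethoxy)phenyl][(2R,3S)-3-(4-(allyloxy)phenyl)oxiran-2-yl]methanone F5. The hydroperoxide anion attacks only the enone and leaves the geranyl alkenes alone, and the (αR,βS) sense is expected by analogy with the parent chalcone.
- Pd(PPh3)4/morpholine then removes both allyl groups. The freed ring A phenol should open the epoxide at the benzylic carbon with inversion, helped by the para-oxygen of ring B, to give 20 with C3 fixed by the epoxide.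
- Enantiomeric purity would be raised by crystallisation if needed.

Step 9. The two carbonyl-flanking phenols may be discriminated incompletely, and alkylation may run on to the tris-MOM ether. The fallback replaces acetal alkylation by steric discrimination with a bulky silyl chloride. It sets out from 16 and comes back at the target 21.
- TIPSCl/imidazole (DMF, 0 °C) should silylate the two unhindered phenols to give (R)-3-[4-(allyloxy)phenyl]-1-[3-geranyl-2-hydroxy-4,6-bis(triisopropylsilyloxy)phenyl]-2-hydroxypropan-1-one F6.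
- Deallylation as in step 10 gives (R)-1-[3-geranyl-2-hydroxy-4,6-bis(triisopropylsilyloxy)phenyl]-2-hydroxy-3-(4-hydroxyphenyl)propan-1-one F7.
- Ag2O closure as in step 11 gives (2R,3R)-8-geranyl-3-hydroxy-2-(4-hydroxyphenyl)-5,7-bis(triisopropylsilyloxy)chroman-4-one F8.
- HF·pyridine (THF, 0 °C) gives 21, which also removes the acid treatment of the geranylated flavanonol in step 12.

Step 8. The geranyl chain may cyclise under acid onto the newly freed flanking phenols, in competition with slow cleavage of the non-chelated MOM ether. The fallback introduces the geranyl group only after the acid step, by C-alkylation of a symmetric acylphloroglucinol. It sets out from aryllithium 11 and amide 7 and comes back at 16.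
- Addition of 11 to 7 (THF, −78 → 0 °C) gives (R)-3-[4-(allyloxy)phenyl]-2-(tert-butyldimethylsilyloxy)-1-[2,4,6-tris(methoxymethoxy)phenyl]propan-1-one F9.
- HCl/MeOH, now with no geranyl group in the molecule, gives (R)-3-[4-(allyloxy)phenyl]-2-hydroxy-1-(2,4,6-trihydroxyphenyl)propan-1-one F10.
- C-geranylation with 10 (K2CO3, acetone, 23 °C) gives 16; the two free ring positions are equivalent, so only mono- versus di-alkylation has to be controlled.

**Further compounds**

F1 | step 11 | 1-(3-geranyl-2,4,6-trihydroxyphenyl)ethanone | CC(C)=CCC/C(C)=C/Cc1c(O)cc(O)c(C(C)=O)c1O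
F2 | step 11 | 1-[3-geranyl-2-hydroxy-4,6-bis(methoxymethoxy)phenyl]ethanone | CC(C)=CCC/C(C)=C/Cc1c(OCOC)cc(OCOC)c(C(C)=O)c1O
F3 | step 11 | 1-[2-(allyloxy)-3-geranyl-4,6-bis(methoxymethoxy)phenyl]ethanone | CC(C)=CCC/C(C)=C/Cc1c(OCOC)cc(OCOC)c(C(C)=O)c1OCC=C
F4 | step 11 | (E)-1-[2-(allyloxy)-3-geranyl-4,6-bis(methoxymethoxy)phenyl]-3-[4-(allyloxy)phenyl]prop-2-en-1-one | CC(C)=CCC/C(C)=C/Cc1c(OCOC)cc(OCOC)c(C(=O)/C=C/c2ccc(OCC=C)cc2)c1OCC=C
F5 | step 11 | [2-(allyloxy)-3-geranyl-4,6-bis(methoxymethoxy)phenyl][(2R,3S)-3-(4-(allyloxy)phenyl)oxiran-2-yl]methanone | CC(C)=CCC/C(C)=C/Cc1c(OCOC)cc(OCOC)c(C(=O)[C@@H]2O[C@H]2c3ccc(OCC=C)cc3)c1OCC=C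
F6 | step 9 | (R)-3-[4-(allyloxy)phenyl]-1-[3-geranyl-2-hydroxy-4,6-bis(triisopropylsilyloxy)phenyl]-2-hydroxypropan-1-one | CC(C)=CCC/C(C)=C/Cc1c(O[Si](C(C)C)(C(C)C)C(C)C)cc(O[Si](C(C)C)(C(C)C)C(C)C)c(C(=O)[C@H](O)Cc2ccc(OCC=C)cc2)c1O
F7 | step 9 | (R)-1-[3-geranyl-2-hydroxy-4,6-bis(triisopropylsilyloxy)phenyl]-2-hydroxy-3-(4-hydroxyphenyl)propan-1-one | CC(C)=CCC/C(C)=C/Cc1c(O[Si](C(C)C)(C(C)C)C(C)C)cc(O[Si](C(C)C)(C(C)C)C(C)C)c(C(=O)[C@H](O)Cc2ccc(O)cc2)c1O
F8 | step 9 | (2R,3R)-8-geranyl-3-hydroxy-2-(4-hydroxyphenyl)-5,7-bis(triisopropylsilyloxy)chroman-4-one | CC(C)=CCC/C(C)=C/Cc1c(O[Si](C(C)C)(C(C)C)C(C)C)cc(O[Si](C(C)C)(C(C)C)C(C)C)c2c1O[C@H](c1ccc(O)cc1)[C@@H](O)C2=O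
F9 | step 8 | (R)-3-[4-(allyloxy)phenyl]-2-(tert-butyldimethylsilyloxy)-1-[2,4,6-tris(methoxymethoxy)phenyl]propan-1-one | COCOc1cc(OCOC)c(C(=O)[C@H](O[Si](C)(C)C(C)(C)C)Cc2ccc(OCC=C)cc2)c(OCOC)c1
F10 | step 8 | (R)-3-[4-(allyloxy)phenyl]-2-hydroxy-1-(2,4,6-trihydroxyphenyl)propan-1-one | Oc1cc(O)c(C(=O)[C@H](O)Cc2ccc(OCC=C)cc2)c(O)c1
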